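**Strategy**

The target is the linoleate of a C17 dienediyne alcohol whose only ring is the trans-oxirane C9–O–C10. Everything rests on closing that oxirane last on the finished carbon skeleton. A D-fructose-derived chiral dioxirane transfers one oxygen atom to the C9=C10 (E)-alkene, the only electron-rich 1,2-dialkyl alkene present. This forms both C–O bonds and the 9R,10R centres at once, while the C1=C2 vinyl group and the C4–C7 diyne stay untouched. The precursor is the (3S)-TBS ether of (E)-heptadeca-1,9-diene-4,6-diyn-3-ol, assembled from a silylbutadiyne, acrolein and (E)-dec-2-enyl bromide, with C3 set by lipase resolution. Desilylation and esterification with linoleic acid finish the synthesis.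

Key step: step 7

Remark on the structure: CIP analysis of the target gives 3S at the carbinol carbon and 9R,10R for a trans-2,3-dialkyloxirane, with a (9Z,12Z)-octadeca-9,12-dienoyl ester on O3; the route is planned for exactly this array.

Remark on the precursor: O3 is carried as the TBS ether, because a free carbinol would expose the doubly activated C3–H to the dioxirane and an ester would not survive pH 10.5; the epoxidation is run at the pH of about 10.5 that the ketone needs, since carbonate cannot deprotonate C8.

Remark on the resolution: the sense of the lipase step is assumed from the empirical size rule for secondary alcohols (Kazlauskas rule); the configuration of the recovered alcohol should be checked as its Mosher esters before it is carried on.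

**Route**

Step 1
Reactants: 1 1,4-bis(trimethylsilyl)buta-1,3-diyne; 2 acrolein
Product: 4 racemic 7-(trimethylsilyl)hepta-1-en-4,6-diyn-3-ol, via lithium 4-(trimethylsilyl)buta-1,3-diynide 3 (not isolated)
Conditions: MeLi·LiBr (1.05 equiv), THF, rt; then acrolein, −78 °C; aq NH4Cl
Reagents that add atoms: none
Why: Methyllithium cleaves one C–Si bond only, because the lithium diynide formed resists a second attack, and the acetylide then adds 1,2 to the aldehyde at low temperature (nucleophilic alkynylation), giving C3 as a racemate.

Step 2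
Reactants: 4 racemic 7-(trimethylsilyl)hepta-1-en-4,6-diyn-3-ol
Product: 5 (S)-7-(trimethylsilyl)hepta-1-en-4,6-diyn-3-ol
Conditions: Novozym 435 (immobilised Candida antarctica lipase B), vinyl acetate, hexane, 30 °C, taken past half conversion; chromatographic separation from the acetate
Reagents that add atoms: none
Why: Lipase kinetic resolution by irreversible transesterification, in which the rod-like silyldiynyl group acts as the large substituent and vinyl as the medium one, so the enzyme should acylate the R alcohol and leave the S alcohol, whose enantiomeric purity rises with conversion.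

Step 3
Reactants: 5 (S)-7-(trimethylsilyl)hepta-1-en-4,6-diyn-3-ol
Product: 6 (S)-tert-butyldimethyl{[7-(trimethylsilyl)hepta-1-en-4,6-diyn-3-yl]oxy}silane
Conditions: TBSCl, imidazole, CH2Cl2, 0 °C → rt
Reagents that add atoms: tert-butyldimethylsilyl chloride, CC(C)(C)[Si](C)(C)Cl
Why: Imidazole-promoted O-silylation of a secondary alcohol, which leaves the C3–O bond and therefore the configuration untouched.

Step 4
Reactants: 6 (S)-tert-butyldimethyl{[7-(trimethylsilyl)hepta-1-en-4,6-diyn-3-yl]oxy}silane
Product: 7 (S)-tert-butyl(hepta-1-en-4,6-diyn-3-yloxy)dimethylsilane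
Conditions: K2CO3 (cat.), MeOH, 0 °C; used at once, cold and in the dark
Reagents that add atoms: none
Why: Methoxide-induced protodesilylation of a silylalkyne, which is far faster than cleavage of the hindered O–Si bond of the TBS ether.

Step 5
Reactants: 8 (E)-dec-2-en-1-ol
Product: 9 (E)-1-bromodec-2-ene
Conditions: CBr4, PPh3, CH2Cl2, 0 °C
Reagents that add atoms: carbon tetrabromide, BrC(Br)(Br)Br
Why: Appel bromination, in which bromide displaces the oxyphosphonium group at the primary carbon by SN2, so the bromide should form without allylic transposition and with the E geometry intact.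

Step 6
Reactants: 7 (S)-tert-butyl(hepta-1-en-4,6-diyn-3-yloxy)dimethylsilane; 9 (E)-1-bromodec-2-ene
Product: 11 tert-butyl{[(3S,9E)-heptadeca-1,9-dien-4,6-diyn-3-yl]oxy}dimethylsilane, via copper diynide 10 (not isolated)
Conditions: CuI (1 equiv), NaI (1 equiv), K2CO3 (1.5 equiv), DMF, rt, argon, dark
Reagents that add atoms: none
Why: Coupling of a terminal alkyne with a primary allylic halide through the monovalent copper acetylide (the allylic iodide forms in situ), which is expected to join C7 to the α-carbon C8 with retention of the E alkene and gives the skipped enediyne.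

Step 7
Reactants: 11 tert-butyl{[(3S,9E)-heptadeca-1,9-dien-4,6-diyn-3-yl]oxy}dimethylsilane
Product: 12 tert-butyl({(3S)-8-[(2R,3R)-3-heptyloxiran-2-yl]oct-1-en-4,6-diyn-3-yl}oxy)dimethylsilane
Conditions: D-fructose-derived ketone (1,2:4,5-di-O-isopropylidene-β-D-erythro-2,3-hexodiulo-2,6-pyranose, 0.3 equiv), KHSO5 (as Oxone, 2KHSO5·KHSO4·K2SO4, 1.4 equiv) and K2CO3 (5.8 equiv) added simultaneously over 2–3 h, Bu4NHSO4 (cat.), MeCN–CH2(OMe)2 (1:2)/aq Na2B4O7–Na2EDTA buffer, pH about 10.5, −10 → 0 °C
Reagents that add atoms: potassium peroxymonosulfate (KHSO5, the active salt of Oxone), [K+].[O-]S(=O)(=O)OO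
Why: KHSO5 turns the ketone into its chiral dioxirane, which passes one oxygen atom to the C9=C10 π bond in a concerted spiro transition state and returns the ketone to the cycle. The closest known reaction type is the Shi epoxidation of unfunctionalised trans-1,2-disubstituted alkenes, enynes included. The oxirane closes in a single [2+1] oxygen-atom transfer in which C9–O and C10–O form on the same face, so the E geometry is carried stereospecifically into the trans ring. C9 and C10 are both set by the catalyst: in the spiro approach the two alkene chains point away from the fused dioxolane of the dioxirane, which for the D-fructose series delivers oxygen to the face giving 9R,10R, while C3, six bonds away along the rigid diyne rod, should exert no influence. The step needs face selectivity and site selectivity: the electrophilic oxidant should prefer the 1,2-dialkyl alkene to the C1=C2 vinyl group (monosubstituted, inductively deactivated by O3 and the alkyne, shielded by the silyl group) and to the sp carbons of the diyne, and the silyl ether protects the C3–H from oxidation. The pH of about 10.5 suppresses Baeyer–Villiger loss of the ketone and is not basic enough to deprotonate the C8 methylene.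

Step 8
Reactants: 12 tert-butyl({(3S)-8-[(2R,3R)-3-heptyloxiran-2-yl]oct-1-en-4,6-diyn-3-yl}oxy)dimethylsilane
Product: 13 (3S)-8-[(2R,3R)-3-heptyloxiran-2-yl]oct-1-en-4,6-diyn-3-ol
Conditions: Bu4NF (1.1 equiv), AcOH (1.1 equiv), THF, 0 °C
Reagents that add atoms: none
Why: Fluoride-driven cleavage of the O–Si bond, with acetic acid buffering the alkoxide so that neither the oxirane nor the propargylic C8 position is attacked by base.

Step 9
Reactants: 13 (3S)-8-[(2R,3R)-3-heptyloxiran-2-yl]oct-1-en-4,6-diyn-3-ol; 14 linoleic acid
Product: 15 (3S)-8-[(2R,3R)-3-heptyloxiran-2-yl]oct-1-en-4,6-diyn-3-yl (9Z,12Z)-octadeca-9,12-dienoate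
Conditions: EDC·HCl, DMAP (cat.), CH2Cl2, 0 °C → rt, argon, dark
Reagents that add atoms: none
Why: Steglich esterification (carbodiimide activation with DMAP acyl transfer) acylates O3 without breaking the C3–O bond, so the configuration is retained, and the neutral conditions spare the oxirane, the diyne and the Z,Z-diene of the acid.

**Compound list**

1 | 1,4-bis(trimethylsilyl)buta-1,3-diyne | C[Si](C)(C)C#CC#C[Si](C)(C)C | starting material
2 | acrolein | C=CC=O | starting material
3 | lithium 4-(trimethylsilyl)buta-1,3-diynide | [Li]C#CC#C[Si](C)(C)C | intermediate (not isolated)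
4 | racemic 7-(trimethylsilyl)hepta-1-en-4,6-diyn-3-ol | C=CC(O)C#CC#C[Si](C)(C)C | intermediate
5 | (S)-7-(trimethylsilyl)hepta-1-en-4,6-diyn-3-ol | C=C[C@@H](C#CC#C[Si](C)(C)C)O | intermediate
6 | (S)-tert-butyldimethyl{[7-(trimethylsilyl)hepta-1-en-4,6-diyn-3-yl]oxy}silane | C=C[C@@H](C#CC#C[Si](C)(C)C)O[Si](C)(C)C(C)(C)C | intermediate
7 | (S)-tert-butyl(hepta-1-en-4,6-diyn-3-yloxy)dimethylsilane | C=C[C@@H](C#CC#C)O[Si](C)(C)C(C)(C)C | intermediate
8 | (E)-dec-2-en-1-ol | OC/C=C/CCCCCCC | starting material
9 | (E)-1-bromodec-2-ene | BrC/C=C/CCCCCCC | intermediate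
10 | copper diynide of 7, [(S)-5-(tert-butyldimethylsilyloxy)hepta-6-en-1,3-diyn-1-yl]copper | C=C[C@@H](C#CC#C[Cu])O[Si](C)(C)C(C)(C)C | intermediate (not isolated)
11 | tert-butyl{[(3S,9E)-heptadeca-1,9-dien-4,6-diyn-3-yl]oxy}dimethylsilane | C=C[C@@H](C#CC#CC/C=C/CCCCCCC)O[Si](C)(C)C(C)(C)C | intermediate
12 | tert-butyl({(3S)-8-[(2R,3R)-3-heptyloxiran-2-yl]oct-1-en-4,6-diyn-3-yl}oxy)dimethylsilane | C=C[C@@H](C#CC#CC[C@H]1O[C@@H]1CCCCCCC)O[Si](C)(C)C(C)(C)C | intermediate
13 | (3S)-8-[(2R,3R)-3-heptyloxiran-2-yl]oct-1-en-4,6-diyn-3-ol | C=C[C@@H](C#CC#CC[C@H]1O[C@@H]1CCCCCCC)O | intermediate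
14 | linoleic acid, (9Z,12Z)-octadeca-9,12-dienoic acid | OC(=O)CCCCCCC/C=C\C/C=C\CCCCC | starting material
15 | (3S)-8-[(2R,3R)-3-heptyloxiran-2-yl]oct-1-en-4,6-diyn-3-yl (9Z,12Z)-octadeca-9,12-dienoate | C=C[C@@H](C#CC#CC[C@H]1O[C@@H]1CCCCCCC)OC(=O)CCCCCCC/C=C\C/C=C\CCCCC | target

**Step count and risks**

Total step count: 9. Longest linear sequence: 8 steps (1 → 4 → 5 → 6 → 7 → 11 → 12 → 13 → 15); step 5 is a one-step side branch.

Steps most likely to fail:

1. Step 7. The risks are incomplete face discrimination at C9=C10, which would give the 9S,10S diastereomer that is hard to remove; competing oxidation at C1=C2 or at C3–H; and slow turnover of the very lipophilic substrate while the ketone decays. The fallback sets out from 8 and 7 and comes back at 12; it makes the oxirane on the allylic alcohol before the C7–C8 bond is formed. Sharpless asymmetric epoxidation of 8 (Ti(OiPr)4, D-(−)-diethyl tartrate, t-BuOOH, 4 Å molecular sieves, CH2Cl2, −20 °C) should give ((2R,3R)-3-heptyloxiran-2-yl)methanol F1. Triflation (Tf2O, 2,6-lutidine, CH2Cl2, −78 °C) gives ((2R,3R)-3-heptyloxiran-2-yl)methyl trifluoromethanesulfonate F2. Diyne 7 is deprotonated with n-BuLi (THF, −78 °C) to the lithium diynide of 7 F3, which displaces the primary triflate of F2 (THF–DMPU, −78 → −20 °C) to give 12.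

2. Step 6. The risks are attack of the copper acetylide at the γ-carbon of the allylic halide (branched isomer), oxidative dimerisation or decomposition of the terminal diyne, and base-induced isomerisation of the skipped enyne. The fallback sets out from 7 and comes back at 11; it builds the E alkene by olefination instead of allylic substitution. The lithium diynide of 7 F3 (n-BuLi, THF, −78 °C) opens ethylene oxide in the presence of BF3·OEt2 to give (S)-7-(tert-butyldimethylsilyloxy)non-8-ene-3,5-diyn-1-ol F4. A Mitsunobu reaction with 1-phenyl-1H-tetrazole-5-thiol (PPh3, DIAD, THF, 0 °C) gives 5-{[(S)-7-(tert-butyldimethylsilyloxy)non-8-ene-3,5-diyn-1-yl]sulfanyl}-1-phenyl-1H-tetrazole F5. Oxidation with H2O2 and catalytic (NH4)6Mo7O24 in EtOH, which does not touch the deactivated vinyl group or the diyne, gives 5-{[(S)-7-(tert-butyldimethylsilyloxy)non-8-ene-3,5-diyn-1-yl]sulfonyl}-1-phenyl-1H-tetrazole F6. Julia–Kocienski olefination of F6 with octanal (KN(SiMe3)2 added to both partners, DME, −60 °C → rt) should give 11, with the E geometry expected for this sulfone type with unbranched partners.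

3. Step 2. The risks are insufficient discrimination between the enantiomers by the enzyme (vinyl against diynyl) or very slow acylation, leaving 5 with inadequate enantiomeric purity. The fallback sets out from 4 and comes back at 5; it is an oxidative kinetic resolution in which the catalyst reads the allylic alcohol itself. Sharpless kinetic resolution (Ti(OiPr)4, L-(+)-diisopropyl tartrate, t-BuOOH 0.6 equiv, 4 Å molecular sieves, CH2Cl2, −20 °C) should epoxidise the R alcohol to the erythro epoxy alcohol (1S)-1-[(2R)-oxiran-2-yl]-5-(trimethylsilyl)penta-2,4-diyn-1-ol F7. The slow-reacting S alcohol 5 is recovered and separated by chromatography.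

**Further compounds**

F1 | step 7 | ((2R,3R)-3-heptyloxiran-2-yl)methanol | OC[C@H]1O[C@@H]1CCCCCCC
F2 | step 7 | ((2R,3R)-3-heptyloxiran-2-yl)methyl trifluoromethanesulfonate | FC(F)(F)S(=O)(=O)OC[C@H]1O[C@@H]1CCCCCCC
F3 | step 7 | lithium diynide of 7, [(S)-5-(tert-butyldimethylsilyloxy)hepta-6-en-1,3-diyn-1-yl]lithium | C=C[C@@H](C#CC#C[Li])O[Si](C)(C)C(C)(C)C
F4 | step 6 | (S)-7-(tert-butyldimethylsilyloxy)non-8-ene-3,5-diyn-1-ol | C=C[C@@H](C#CC#CCCO)O[Si](C)(C)C(C)(C)C
F5 | step 6 | 5-{[(S)-7-(tert-butyldimethylsilyloxy)non-8-ene-3,5-diyn-1-yl]sulfanyl}-1-phenyl-1H-tetrazole | C=C[C@@H](C#CC#CCCSc1nnnn1-c1ccccc1)O[Si](C)(C)C(C)(C)C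
F6 | step 6 | 5-{[(S)-7-(tert-butyldimethylsilyloxy)non-8-ene-3,5-diyn-1-yl]sulfonyl}-1-phenyl-1H-tetrazole | C=C[C@@H](C#CC#CCCS(=O)(=O)c1nnnn1-c1ccccc1)O[Si](C)(C)C(C)(C)C
F7 | step 2 | (1S)-1-[(2R)-oxiran-2-yl]-5-(trimethylsilyl)penta-2,4-diyn-1-ol | C1O[C@H]1[C@H](C#CC#C[Si](C)(C)C)O
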